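**Plan**

- Retrosynthesis first cuts both C–C bonds of the CH2 bridge (ring A carbon–CH2 and CH2–C2 of ring B). This leaves prenylated acylphloroglucinol 21, made from phloroglucinol, and the chiral ring B trione 18.
- In 18 the C3 and C5 oxygens, the C6 methyl and the isopropyl of the side-chain ketone are removed, leading back to formyl enone 9.
- Ring B (C1 ketone, C2 bridge carbon, C3 C–OH, C4 quaternary, C5 C–OH, C6 C–Me) is a six-membered carbocycle whose all-carbon stereocentre C4 carries an acyl carbon and sits 1,4 to the ketone carbon C1. That is the pattern of a [4+2] adduct of an α-substituted acrolein with a 2-oxygenated butadiene, so C3–C4 and C5–C6 are cut.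
- Forward: Claisen rearrangement and α-methylenation give 2-prenylacrolein 6, and its cycloaddition with aminosiloxy diene 7 closes ring B, the only ring built. Isopropyl addition, C6 methylation, dehydrogenation, twofold β-oxygenation and oxidation then give 18, which is joined last to ring A.
- Stereochemistry: C4 is the only stereocentre and is set by the chiral diol catalyst in the cycloaddition. The enone flank (C2/C3) and the saturated flank (C5/C6) stay different at every stage, so methyl goes to C6 and the bridge to C2 without loss of chirality.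

Key step: step 3

Assumption: stereocentres that are destroyed later (side-chain carbinol carbon, C6 of 12, oxirane and ring carbinol carbons of 15–17) are carried as mixtures and left open in the SMILES; the (4R,5R)-diol is taken as the catalyst enantiomer that gives (R)-9, and its mirror image is used if a test run shows the opposite sense.

**Step 1**
Reactants: 1 2-methylbut-3-en-2-ol; 2 ethyl vinyl ether
Product: 5 5-methylhex-4-enal, via mixed acetal 3 (not isolated), via allyl vinyl ether 4 (not isolated)
Conditions: 2 (3 equiv), H3PO4 (cat.), sealed vessel, 150 °C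
Reagents that add atoms: none
Why: Acid-catalysed vinyl transfer (acetal formation, then loss of ethanol) gives the tertiary allyl vinyl ether, which on heating undergoes the Claisen [3,3]-sigmatropic rearrangement to the γ,δ-unsaturated aldehyde with the trisubstituted alkene of the future prenyl group.

**Step 2**
Reactants: 5 5-methylhex-4-enal
Product: 6 5-methyl-2-methylidenehex-4-enal (2-prenylacrolein)
Conditions: 37% aq. CH2O, pyrrolidine (10 mol%), EtCO2H (10 mol%), iPrOH, 45 °C
Reagents that add atoms: formaldehyde, C=O
Why: This is the amine-catalysed α-methylenation of an aldehyde (Mannich condensation of the enamine with formaldehyde, then β-elimination of the amine), which should stop cleanly at the 2-substituted acrolein because the product has no α-hydrogen.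

**Step 3**
Reactants: 6 2-prenylacrolein; 7 (E)-1-(dimethylamino)-3-(tert-butyldimethylsilyloxy)buta-1,3-diene
Product: 9 (1R)-1-(3-methylbut-2-enyl)-4-oxocyclohex-2-ene-1-carbaldehyde, via cycloadduct 8 (not isolated)
Conditions: (4R,5R)-2,2-dimethyl-α,α,α′,α′-tetra(1-naphthyl)-1,3-dioxolane-4,5-dimethanol (20 mol%), toluene, −80 °C; then aq. HF, MeCN, 0 °C
Reagents that add atoms: none
Why: One hydroxyl of the diol hydrogen-bonds to the formyl oxygen of 6 (reinforced by the internal hydrogen bond from the second hydroxyl), which lowers the dienophile LUMO and lets a naphthyl group shield one face of the enal. Diene 7 then adds in a concerted, asynchronous, suprafacial [4+2] cycloaddition through an endo transition state, its nucleophilic CH2 terminus bonding to the acrolein CH2 (C5–C6) and its amino-bearing terminus to the substituted carbon (C3–C4). The closest known reaction type is the hydrogen-bond-catalysed Diels–Alder reaction of 1-amino-3-siloxybutadienes with α-substituted acroleins. Ring B closes as a six-membered carbocycle by intermolecular [4+2] cycloaddition, both ring bonds forming in the same step. The quaternary stereocentre C4 is set under catalyst control over the enantiofaces of 6, while the amino-bearing centre of 8 disappears when aqueous HF ionises the allylic amine and removes the silyl group to unveil the enone. The step needs regio- and enantioselectivity: the first is secured by the amino and siloxy donors, which both polarise the diene toward its CH2 terminus and match it with the enal β-carbon, the second by the diol, and the unactivated prenyl alkene should stay a spectator.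

**Step 4**
Reactants: 9 (1R)-1-(3-methylbut-2-enyl)-4-oxocyclohex-2-ene-1-carbaldehyde
Product: 10 (4R)-4-(1-hydroxy-2-methylpropyl)-4-(3-methylbut-2-enyl)cyclohex-2-en-1-one (both carbinol epimers)
Conditions: iPrMgCl (1.05 equiv), THF, −78 °C; aq. NH4Cl
Reagents that add atoms: isopropylmagnesium chloride, CC(C)[Mg]Cl
Why: In this Grignard 1,2-addition the aldehyde, though neopentylic, is much more electrophilic than the conjugated ketone, so one equivalent at low temperature should be consumed at the formyl group; the new carbinol centre is not controlled and is erased in step 11.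

**Step 5**
Reactants: 10 (4R)-4-(1-hydroxy-2-methylpropyl)-4-(3-methylbut-2-enyl)cyclohex-2-en-1-one
Product: 11 (4R)-4-(3-methylbut-2-enyl)-4-[2-methyl-1-(triethylsilyloxy)propyl]cyclohex-2-en-1-one
Conditions: Et3SiOTf, 2,6-lutidine, CH2Cl2, −78 → 0 °C
Reagents that add atoms: triethylsilyl trifluoromethanesulfonate, CC[Si](CC)(CC)OS(=O)(=O)C(F)(F)F
Why: Silyl triflate silylation is strong enough for the hindered carbinol, and the ether is needed because a free alkoxide on the C4 side chain would fragment by retro-aldol cleavage with aromatisation once the dienone is made.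

**Step 6**
Reactants: 11 (4R)-4-(3-methylbut-2-enyl)-4-[2-methyl-1-(triethylsilyloxy)propyl]cyclohex-2-en-1-one
Product: 12 (4S)-6-methyl-4-(3-methylbut-2-enyl)-4-[2-methyl-1-(triethylsilyloxy)propyl]cyclohex-2-en-1-one (C6 epimers)
Conditions: LiN(iPr)2 (1.1 equiv), THF, −78 °C; MeI, −78 → −20 °C
Reagents that add atoms: iodomethane, CI
Why: In this kinetic enolate alkylation the amide base can only remove a C6 proton (the γ-carbon C4 is quaternary), so the cross-conjugated enolate is methylated on the saturated flank; the C6 centre is uncontrolled and is removed in step 7.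

**Step 7**
Reactants: 12 (4S)-6-methyl-4-(3-methylbut-2-enyl)-4-[2-methyl-1-(triethylsilyloxy)propyl]cyclohex-2-en-1-one
Product: 14 (4R)-2-methyl-4-(3-methylbut-2-enyl)-4-[2-methyl-1-(triethylsilyloxy)propyl]cyclohexa-2,5-dien-1-one, via trimethylsilyl dienol ether 13 (not isolated)
Conditions: LiN(iPr)2, Me3SiCl, THF, −78 → 0 °C; then Pd(OAc)2 (1.1 equiv), MeCN, 25 °C
Reagents that add atoms: none
Why: Saegusa–Ito oxidation: the only possible silyl enol ether (toward C6) gives an oxa-π-allyl complex of divalent palladium, and β-hydride elimination from C5 should deliver the endocyclic methyl-substituted enone, so the cross-conjugated dienone stays chiral because only one flank carries methyl.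

**Step 8**
Reactants: 14 (4R)-2-methyl-4-(3-methylbut-2-enyl)-4-[2-methyl-1-(triethylsilyloxy)propyl]cyclohexa-2,5-dien-1-one
Product: 15 (4R)-2,3:5,6-diepoxy-2-methyl-4-(3-methylbut-2-enyl)-4-[2-methyl-1-(triethylsilyloxy)propyl]cyclohexan-1-one (oxirane configurations open)
Conditions: 30% H2O2 (excess), NaOH (cat.), MeOH, 0 → 25 °C
Reagents that add atoms: hydrogen peroxide, OO
Why: Weitz–Scheffer nucleophilic epoxidation attacks only the two electron-poor enone double bonds (the prenyl alkene is inert to hydroperoxide anion), with entry expected anti to the bulky siloxyalkyl group; the oxirane centres are transient.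

**Step 9**
Reactants: 15 (4R)-2,3:5,6-diepoxy-2-methyl-4-(3-methylbut-2-enyl)-4-[2-methyl-1-(triethylsilyloxy)propyl]cyclohexan-1-one
Product: 16 (4R)-3,5-dihydroxy-2-methyl-4-(3-methylbut-2-enyl)-4-[2-methyl-1-(triethylsilyloxy)propyl]cyclohexan-1-one (ring carbinol and C2 epimers)
Conditions: SmI2 (4.5 equiv), THF/MeOH, −90 °C
Reagents that add atoms: none
Why: Samarium diiodide reduction of α,β-epoxy ketones (ketyl formation, scission of the Cα–O bond, protonation of the samarium enolate) should open both oxiranes to β-hydroxy ketones at a temperature where neither dehydration nor retro-aldol cleavage competes.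

**Step 10**
Reactants: 16 (4R)-3,5-dihydroxy-2-methyl-4-(3-methylbut-2-enyl)-4-[2-methyl-1-(triethylsilyloxy)propyl]cyclohexan-1-one
Product: 17 (4S)-3,5-dihydroxy-4-(1-hydroxy-2-methylpropyl)-2-methyl-4-(3-methylbut-2-enyl)cyclohexan-1-one
Conditions: HF·pyridine, pyridine, THF, 0 °C
Reagents that add atoms: none
Why: Buffered fluoride desilylation removes the triethylsilyl ether under weakly acidic conditions that should leave the two β-hydroxy ketone units and the prenyl group untouched.

**Step 11**
Reactants: 17 (4S)-3,5-dihydroxy-4-(1-hydroxy-2-methylpropyl)-2-methyl-4-(3-methylbut-2-enyl)cyclohexan-1-one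
Product: 18 (4R)-3,5-dihydroxy-2-methyl-4-(2-methylpropanoyl)-4-(3-methylbut-2-enyl)cyclohexa-2,5-dien-1-one (enol form of the 1,3,5-trione)
Conditions: 2-iodoxybenzoic acid (6 equiv), EtOAc, 70 °C
Reagents that add atoms: none
Why: 2-Iodoxybenzoic acid oxidation of secondary alcohols, the method of choice for turning β-hydroxy ketones into β-diketones without base, should convert all three carbinols in one operation, and the product enolises to the vinylogous acid while the non-enolisable C4 centre is untouched.

**Step 12**
Reactants: 19 phloroglucinol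
Product: 20 2-methyl-1-(2,4,6-trihydroxyphenyl)propan-1-one
Conditions: iPrCOCl, AlCl3 (3.5 equiv), PhNO2, 65 °C; aq. HCl work-up
Reagents that add atoms: 2-methylpropanoyl chloride, CC(C)C(=O)Cl
Why: Friedel–Crafts acylation of the highly activated arene should stop after one acyl group because the chelated aryl ketone deactivates the ring.

**Step 13**
Reactants: 20 2-methyl-1-(2,4,6-trihydroxyphenyl)propan-1-one
Product: 21 2-methyl-1-[2,4,6-trihydroxy-3-(3-methylbut-2-enyl)phenyl]propan-1-one
Conditions: prenyl bromide (1.0 equiv), 10% aq. KOH, 0 °C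
Reagents that add atoms: 1-bromo-3-methylbut-2-ene, CC(C)=CCBr
Why: C-alkylation of the ambident acylphloroglucinol phenoxide in water favours carbon over oxygen, and one equivalent of halide at 0 °C should give mainly the mono-prenyl compound, separable from the diprenyl by-products.

**Step 14**
Reactants: 21 2-methyl-1-[2,4,6-trihydroxy-3-(3-methylbut-2-enyl)phenyl]propan-1-one
Product: 22 1-[3-[(dimethylamino)methyl]-2,4,6-trihydroxy-5-(3-methylbut-2-enyl)phenyl]-2-methylpropan-1-one
Conditions: CH2=NMe2+ I− (1.05 equiv), MeCN, 25 °C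
Reagents that add atoms: N,N-dimethylmethyleneiminium iodide, C=[N+](C)C.[I-]
Why: Mannich aminomethylation with a preformed iminium salt can only occur at the single free nuclear position and, with no free formaldehyde present, should not give the symmetrical ring A dimer.

**Step 15**
Reactants: 18 (4R)-3,5-dihydroxy-2-methyl-4-(2-methylpropanoyl)-4-(3-methylbut-2-enyl)cyclohexa-2,5-dien-1-one; 22 the ring A Mannich base
Product: 24 (4S)-3,5-dihydroxy-6-methyl-4-(2-methylpropanoyl)-4-(3-methylbut-2-enyl)-2-{[2,4,6-trihydroxy-3-(2-methylpropanoyl)-5-(3-methylbut-2-enyl)phenyl]methyl}cyclohexa-2,5-dien-1-one, via ortho-quinone methide 23 (not isolated)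
Conditions: 1,4-dioxane, 60 °C
Reagents that add atoms: none
Why: The acidic trione protonates the benzylic amine, phenol-assisted loss of dimethylamine gives the ortho-quinone methide, and Michael addition of the trione enolate through its unsubstituted C2 forms the bridge; C4 is not involved, and the CIP descriptor changes from R to S only because the new substituent changes the priorities.

**Compound list**

1 | 2-methylbut-3-en-2-ol | CC(C)(O)C=C | starting material
2 | ethyl vinyl ether | C=COCC | starting material
3 | 3-(1-ethoxyethoxy)-3-methylbut-1-ene (mixed acetal) | CCOC(C)OC(C)(C)C=C | intermediate (not isolated)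
4 | 3-ethenyloxy-3-methylbut-1-ene (allyl vinyl ether) | C=COC(C)(C)C=C | intermediate (not isolated)
5 | 5-methylhex-4-enal | CC(C)=CCCC=O | intermediate
6 | 5-methyl-2-methylidenehex-4-enal (2-prenylacrolein) | C=C(CC=C(C)C)C=O | intermediate
7 | (E)-1-(dimethylamino)-3-(tert-butyldimethylsilyloxy)buta-1,3-diene | CN(C)/C=C/C(=C)O[Si](C)(C)C(C)(C)C | starting material
8 | (1R,2R)-4-(tert-butyldimethylsilyloxy)-2-(dimethylamino)-1-(3-methylbut-2-enyl)cyclohex-3-ene-1-carbaldehyde (endo cycloadduct, formyl cis to amino) | CN(C)[C@@H]1C=C(O[Si](C)(C)C(C)(C)C)CC[C@]1(CC=C(C)C)C=O | intermediate (not isolated)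
9 | (1R)-1-(3-methylbut-2-enyl)-4-oxocyclohex-2-ene-1-carbaldehyde | O=C1C=C[C@@](CC=C(C)C)(C=O)CC1 | intermediate
10 | (4R)-4-(1-hydroxy-2-methylpropyl)-4-(3-methylbut-2-enyl)cyclohex-2-en-1-one, both carbinol epimers | O=C1C=C[C@@](CC=C(C)C)(C(O)C(C)C)CC1 | intermediate
11 | (4R)-4-(3-methylbut-2-enyl)-4-[2-methyl-1-(triethylsilyloxy)propyl]cyclohex-2-en-1-one | O=C1C=C[C@@](CC=C(C)C)(C(O[Si](CC)(CC)CC)C(C)C)CC1 | intermediate
12 | (4S)-6-methyl-4-(3-methylbut-2-enyl)-4-[2-methyl-1-(triethylsilyloxy)propyl]cyclohex-2-en-1-one, C6 epimers | O=C1C=C[C@@](CC=C(C)C)(C(O[Si](CC)(CC)CC)C(C)C)CC1C | intermediate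
13 | (5S)-1-methyl-5-(3-methylbut-2-enyl)-5-[2-methyl-1-(triethylsilyloxy)propyl]-2-(trimethylsilyloxy)cyclohexa-1,3-diene (trimethylsilyl dienol ether) | CC1=C(O[Si](C)(C)C)C=C[C@@](CC=C(C)C)(C(O[Si](CC)(CC)CC)C(C)C)C1 | intermediate (not isolated)
14 | (4R)-2-methyl-4-(3-methylbut-2-enyl)-4-[2-methyl-1-(triethylsilyloxy)propyl]cyclohexa-2,5-dien-1-one | O=C1C=C[C@@](CC=C(C)C)(C(O[Si](CC)(CC)CC)C(C)C)C=C1C | intermediate
15 | (4R)-2,3:5,6-diepoxy-2-methyl-4-(3-methylbut-2-enyl)-4-[2-methyl-1-(triethylsilyloxy)propyl]cyclohexan-1-one, oxirane configurations open | O=C1C2OC2[C@@](CC=C(C)C)(C(O[Si](CC)(CC)CC)C(C)C)C2OC12C | intermediate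
16 | (4R)-3,5-dihydroxy-2-methyl-4-(3-methylbut-2-enyl)-4-[2-methyl-1-(triethylsilyloxy)propyl]cyclohexan-1-one, epimer mixture at C2, C3, C5 | O=C1CC(O)[C@@](CC=C(C)C)(C(O[Si](CC)(CC)CC)C(C)C)C(O)C1C | intermediate
17 | (4S)-3,5-dihydroxy-4-(1-hydroxy-2-methylpropyl)-2-methyl-4-(3-methylbut-2-enyl)cyclohexan-1-one, epimer mixture at the carbinol carbons and C2 | O=C1CC(O)[C@@](CC=C(C)C)(C(O)C(C)C)C(O)C1C | intermediate
18 | (4R)-3,5-dihydroxy-2-methyl-4-(2-methylpropanoyl)-4-(3-methylbut-2-enyl)cyclohexa-2,5-dien-1-one | O=C1C=C(O)[C@@](CC=C(C)C)(C(=O)C(C)C)C(O)=C1C | intermediate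
19 | phloroglucinol | Oc1cc(O)cc(O)c1 | starting material
20 | 2-methyl-1-(2,4,6-trihydroxyphenyl)propan-1-one | CC(C)C(=O)c1c(O)cc(O)cc1O | intermediate
21 | 2-methyl-1-[2,4,6-trihydroxy-3-(3-methylbut-2-enyl)phenyl]propan-1-one | CC(C)=CCc1c(O)cc(O)c(C(=O)C(C)C)c1O | intermediate
22 | 1-[3-[(dimethylamino)methyl]-2,4,6-trihydroxy-5-(3-methylbut-2-enyl)phenyl]-2-methylpropan-1-one | CC(C)=CCc1c(O)c(CN(C)C)c(O)c(C(=O)C(C)C)c1O | intermediate
23 | 3,5-dihydroxy-6-methylidene-2-(2-methylpropanoyl)-4-(3-methylbut-2-enyl)cyclohexa-2,4-dien-1-one (ortho-quinone methide) | C=C1C(=O)C(C(=O)C(C)C)=C(O)C(CC=C(C)C)=C1O | intermediate (not isolated)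
24 | (4S)-3,5-dihydroxy-6-methyl-4-(2-methylpropanoyl)-4-(3-methylbut-2-enyl)-2-{[2,4,6-trihydroxy-3-(2-methylpropanoyl)-5-(3-methylbut-2-enyl)phenyl]methyl}cyclohexa-2,5-dien-1-one | CC(C)=CCc1c(O)c(CC2=C(O)[C@@](CC=C(C)C)(C(=O)C(C)C)C(O)=C(C)C2=O)c(O)c(C(=O)C(C)C)c1O | target

**Step count**

Total: 15 steps. Longest linear sequence: 12 steps (steps 1–11, then step 15); steps 12–14 form the ring A branch.

**Steps most likely to fail**

1. Step 11 (threefold oxidation). Once the ring carbonyls exist but the hindered side-chain carbinol is still unoxidised, retro-aldol loss of isobutyraldehyde with aromatisation of ring B may compete, as may over-oxidation of the enolised trione at C2 or C6.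
   Fallback: the side-chain ketone is installed before any ring β-carbonyl exists. The route sets out from 15: HF·pyridine removes the silyl group to give (4R)-2,3:5,6-diepoxy-4-(1-hydroxy-2-methylpropyl)-2-methyl-4-(3-methylbut-2-enyl)cyclohexan-1-one F1. Oxidation with 1,1,1-triacetoxy-1,1-dihydro-1,2-benziodoxol-3(1H)-one in CH2Cl2 gives (4R)-2,3:5,6-diepoxy-2-methyl-4-(2-methylpropanoyl)-4-(3-methylbut-2-enyl)cyclohexan-1-one F2. Both α,β-epoxy ketone units are then isomerised to β-diketones with a zerovalent palladium catalyst (Pd(PPh3)4, Ph2PCH2CH2PPh2, toluene, 80–110 °C), which rejoins the route at 18 and bypasses steps 9–11.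

2. Step 8 (double epoxidation). Conjugate attack of hydroperoxide at the two β-carbons next to the crowded quaternary centre may be slow, so the reaction may stall at the mono-epoxide or drift into oxidative ring cleavage.
   Fallback: from 14, a copper-catalysed double conjugate borylation (CuCl, 4,5-bis(diphenylphosphino)-9,9-dimethylxanthene, NaOtBu, bis(pinacolato)diboron, MeOH, THF) gives (4R)-2-methyl-4-(3-methylbut-2-enyl)-4-[2-methyl-1-(triethylsilyloxy)propyl]-3,5-bis(4,4,5,5-tetramethyl-1,3,2-dioxaborolan-2-yl)cyclohexan-1-one F3. Oxidation of both C–B bonds with NaBO3·4H2O in THF/H2O returns to the route at 16.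

3. Step 4 (chemoselective Grignard addition). Addition to the enone carbonyl may compete with addition to the hindered aldehyde.
   Fallback: the ketone is kept masked. Setting out from crude cycloadduct 8 (step 3 before the acid treatment), iPrMgCl in THF at −78 °C meets the aldehyde as the only free carbonyl and gives 1-[(1R,2R)-4-(tert-butyldimethylsilyloxy)-2-(dimethylamino)-1-(3-methylbut-2-enyl)cyclohex-3-en-1-yl]-2-methylpropan-1-ol F4. Aqueous HF in MeCN then eliminates dimethylamine and removes the silyl group, rejoining the route at 10.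

**Further compounds**

F1 | step 11 | (4R)-2,3:5,6-diepoxy-4-(1-hydroxy-2-methylpropyl)-2-methyl-4-(3-methylbut-2-enyl)cyclohexan-1-one | O=C1C2OC2[C@@](CC=C(C)C)(C(O)C(C)C)C2OC12C
F2 | step 11 | (4R)-2,3:5,6-diepoxy-2-methyl-4-(2-methylpropanoyl)-4-(3-methylbut-2-enyl)cyclohexan-1-one | O=C1C2OC2[C@@](CC=C(C)C)(C(=O)C(C)C)C2OC12C
F3 | step 8 | (4R)-2-methyl-4-(3-methylbut-2-enyl)-4-[2-methyl-1-(triethylsilyloxy)propyl]-3,5-bis(4,4,5,5-tetramethyl-1,3,2-dioxaborolan-2-yl)cyclohexan-1-one | O=C1CC(B2OC(C)(C)C(C)(C)O2)[C@@](CC=C(C)C)(C(O[Si](CC)(CC)CC)C(C)C)C(B2OC(C)(C)C(C)(C)O2)C1C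
F4 | step 4 | 1-[(1R,2R)-4-(tert-butyldimethylsilyloxy)-2-(dimethylamino)-1-(3-methylbut-2-enyl)cyclohex-3-en-1-yl]-2-methylpropan-1-ol | CN(C)[C@@H]1C=C(O[Si](C)(C)C(C)(C)C)CC[C@]1(CC=C(C)C)C(O)C(C)C
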